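The data were computed from invented constants; the scatter is artificial.

The target in the gamma flask already reads 23 % at the first reading and shows no trend in the later ones, so what you want is the share of what the partner catches that ends up as target.

all flasks: starting material 0.050 M; temperature 5 °C

| charge | partner | protic impurity | remark | time |
|---|---|---|---|---|
| gamma | 0.035 M | 2.5 mM | the very flask that is asked about, followed so far |  |
| theta | 0.053 M | 2.5 mM | run made earlier |  |
| flask | 0.0350 M | 2.50 mM |  | 4.0 d |

| run | time / h | target / % | starting material / % |
|---|---|---|---|
| gamma | 6.00 | 23 | 7 |
| gamma | 10.0 | 22 | 6 |
| gamma | 15.0 | 21 | 4 |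
| gamma | 20.0 | 22 | 5 |
| gamma | 30.0 | 26 | 3 |
| gamma | 48.0 | 20 | 4 |
| gamma | 72.0 | 23 | 1 |
| theta | 0.667 | 18 | 40 |
| theta | 1.33 | 29 | 25 |
| theta | 2.00 | 31 | 12 |
| theta | 3.00 | 29 | 4 |
| theta | 4.00 | 30 | 4 |
| theta | 5.00 | 34 | 4 |

(each reading ± 1.5 percentage points)

- spring: change nothing and wait 8.0 d more
- midnight: at 4.0 d add partner, 100 % of the amount charged, then wait 8.0 d
- dawn: at 4.0 d raise the temperature by 25 K, then wait 8.0 d
- noon: at 4.0 d take out 90 % of the target then present, then wait 8.0 d

1. target, in percent of the starting material first charged, at 4.0 d
2. the option that brings most further target ("none" if no option brings more than 2 percentage points) (spring / midnight / dawn / noon / none)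
3. target present, with what was taken out counted in, in percent of the starting material first charged, after spring
4. target present, with what was taken out counted in, in percent of the starting material first charged, after midnight

- target taken out counts as made
- the numbers in the tables scatter with a standard deviation of 1.5 percentage points
- additions bring no volume worth counting
- the earlier runs do not show what temperature does; that part of a forecast is a guess

Take gamma in slow motion, with my own bookkeeping. In the first instants I let the protic impurity take one partner each, which leaves usable partner worth 65.0 % of the starting material charged. The crossing where control changes hands lies at [partner] = [starting material] + [protic impurity] = 0.0525 M: gamma stands below it, with partner the limiting reagent, and theta stands just above it. For the middle, theta shows the pace: starting material reads 40 % at 0.667 h and 12 % at 2.00 h, and at the first of these the target already reads 30.0 % of what has gone. At the end, the seven gamma readings average 22.4 % without a trend, while starting material sinks to 1 %.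

So define the capture share, the target plateau as read in gamma divided by usable partner, 34.5 %, about a third. My rule, at 5 °C and with the charges of starting material and protic impurity held as here, is: target equals this share times the smaller of usable partner and starting material charged. Theta, just above the crossing, reads 31.0 % over its last four readings against the 34.5 % that the rule gives it, and that gap is the spread I allow the share. My reckoning for gamma is 22.4 % now and after spring, and 22.7 % after midnight, with the share applied to the 1 % of starting material last read. I have no reading of the uncaught rest, so whether it is dead or in balance with the target is a bet; theta's 30.0 % at its first reading stands beside the share of 34.5 %, so I bet on balance, and so on noon.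

The forecast gave 22.8 % (from 21.3 % to 24.3 %), 23 % after spring, 23.3 % after midnight and none as best option, “barring an unseen reversible reservoir”, which parts from my noon.

The flask gives 22.4 % now, 22.4 % after spring and 24.3 % after midnight; the gains are 0 percentage points for spring, 1.9 points for midnight, 13 points for noon and 24 points for dawn, so the best option is dawn.

    partner + protic impurity → quenched reagent (k = 21.0 M⁻¹ min⁻¹, Ea = 40.0 kJ mol⁻¹)
    target ⇌ isomer of the product (K = 1.90, k = 0.0260 min⁻¹, Ea = 79.0 kJ mol⁻¹, ΔH = −44.0 kJ mol⁻¹)
    starting material ⇌ open intermediate (K = 2.20, k = 0.0310 min⁻¹, Ea = 76.0 kJ mol⁻¹, ΔH = −21.0 kJ mol⁻¹)
    partner → decomposition product (k = 1.70 × 10⁻⁵ min⁻¹, Ea = 109 kJ mol⁻¹)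
    open intermediate + second intermediate → target (k = 1.10 M⁻¹ min⁻¹, Ea = 50.0 kJ mol⁻¹)
    2 open intermediate → homo product (k = 0.0540 M⁻¹ min⁻¹, Ea = 61.0 kJ mol⁻¹)
    partner → second intermediate (k = 0.0310 min⁻¹, Ea = 76.0 kJ mol⁻¹)
    (constants at 5 °C)

In this flask partner passed into second intermediate with a half-life of 0.37 h by that step alone, the step having 100 % of its turnover up to 4.0 d behind it after 9.60 h, while target and isomer of the product relaxed with a half-life of 0.291 h by their own step, both ways together, short against 4.0 d. After 96.0 h they stand in this flask at 22.4 % and 42.6 % of the starting material charged. Take 90 % of that target out as in noon, apply the capture share to the remaining pair, and the gain reckons to 13 points; the flask gives 13 points.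

With 0.14 M of partner, above the crossing, usable partner is worth 275 %, so starting material becomes the smaller term and the rule gives 34.5 %. That neighbouring flask computes to 34.1 %, beside 64.7 % of isomer of the product.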